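**Plan**

- Retrosynthesis: after removal of the five acid-labile groups, the protected target is cut in one operation at C5–CH2 (dihydroxyisopentyl group) and at C6–C1' (chain). This gives an aryl iodide, an (S)-epoxide and a terminal alkene. The alkene is cut at C5'=C6', the aryl iodide at C1–CHO.
- Feature used: in ring A (C1 CHO, C2 OH, C3, C4, C5 dihydroxyisopentyl, C6 chain C1'–C11') the two carbon substituents sit on the neighbours C5 and C6, and C6 lies beside the formyl-bearing C1. An iodide on C6 whose other ortho carbon C1 is blocked lets palladium and norbornene alkylate C5–H and then vinylate C6.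
- Forward: three fragments of three steps each (aryl iodide from 3-iodophenol, epoxide from 2-methylbut-3-en-2-ol, chain alkene from the acetonide of dimethyl L-tartrate and (S)-propylene oxide) are joined in a single three-component coupling that closes no ring, then deprotected.
- Stereochemistry: C10' comes from (S)-propylene oxide, C3' and C4' from L-tartaric acid, and the side-chain carbinol from a kinetically resolved epoxide whose stereocentre is not touched on opening. C5'=C6' is set E by metathesis and C1'=C2' E by syn β-hydride elimination.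

Key step: step 11

Assumption: in the hydrolytic kinetic resolution the (R,R) cobalt–salen catalyst is taken to hydrolyse the enantiomer of the racemic epoxide that corresponds in space to (S)-propylene oxide (here it carries the descriptor R), so the (S)-epoxide is recovered; the tartrate acetonide and but-3-enylmagnesium bromide are bought.

**Route**

Step 1
Reactants: 1 3-iodophenol
Product: 2 1-iodo-3-(methoxymethoxy)benzene
Conditions: MOMCl, i-Pr2NEt, CH2Cl2, 0 → 25 °C
Reagents that add atoms: chloromethyl methyl ether (MOMCl), COCCl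
Why: Williamson-type O-alkylation of the phenol with the chloromethyl ether is fast under amine base and installs the group that directs the metalation in step 2.

Step 2
Reactants: 2 1-iodo-3-(methoxymethoxy)benzene
Product: 4 2-iodo-6-(methoxymethoxy)benzaldehyde, via aryllithium 3 (not isolated)
Conditions: LiN(i-Pr)2 (1.1 equiv), THF, −78 °C; DMF, −78 → −40 °C; H2O
Reagents that add atoms: N,N-dimethylformamide (DMF), CN(C)C=O
Why: Directed ortho-metalation followed by Bouveault formylation: the hydrogen between iodine and the methoxymethoxy group is the only doubly activated one, the amide base deprotonates without iodine–lithium exchange, and the aryllithium held at −78 °C is trapped by DMF before it can lose LiI.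

Step 3
Reactants: 4 2-iodo-6-(methoxymethoxy)benzaldehyde
Product: 5 2-[2-iodo-6-(methoxymethoxy)phenyl]-1,3-dioxolane
Conditions: Me3SiOCH2CH2OSiMe3, Me3SiOTf (5 mol %), CH2Cl2, −78 → −20 °C; pyridine
Reagents that add atoms: 1,2-bis(trimethylsilyloxy)ethane, C[Si](C)(C)OCCO[Si](C)(C)C
Why: Noyori acetalisation converts even a di-ortho-substituted aldehyde at low temperature under aprotic conditions in which the aryl methoxymethyl ether is not exchanged.

Step 4
Reactants: 6 2-methylbut-3-en-2-ol
Product: 7 3-(methoxymethoxy)-3-methylbut-1-ene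
Conditions: MOMCl, i-Pr2NEt, CH2Cl2, 0 → 40 °C
Reagents that add atoms: chloromethyl methyl ether (MOMCl), COCCl
Why: O-alkylation of the tertiary alcohol with the reactive chloromethyl ether gives an acetal-type ether which, unlike a silyl ether, cannot migrate to the neighbouring alkoxide that is formed in step 11.

Step 5
Reactants: 7 3-(methoxymethoxy)-3-methylbut-1-ene
Product: 8 rac-2-[2-(methoxymethoxy)propan-2-yl]oxirane
Conditions: Oxone (2KHSO5·KHSO4·K2SO4), CF3COCH3, NaHCO3, MeCN/aq. Na2EDTA, 0 °C
Reagents that add atoms: potassium peroxymonosulfate (from Oxone), [K+].[O-]S(=O)(=O)OO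
Why: Dioxirane epoxidation with methyl(trifluoromethyl)dioxirane generated in the flask oxidises hindered, electron-poor monosubstituted alkenes under buffered neutral conditions that spare the acetal; the product is racemic.

Step 6
Reactants: 8 rac-2-[2-(methoxymethoxy)propan-2-yl]oxirane
Product: 9 (S)-2-[2-(methoxymethoxy)propan-2-yl]oxirane
Conditions: (R,R)-Co(salen)(OAc) (2 mol %; salen = N,N'-bis(3,5-di-tert-butylsalicylidene)cyclohexane-1,2-diamine dianion), H2O (0.55 equiv), THF, 0 → 25 °C; distillation
Reagents that add atoms: none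
Why: Jacobsen hydrolytic kinetic resolution: the chiral complex of trivalent cobalt delivers water to the CH2 terminus of the (R)-epoxide much faster than to its antipode, so the (S)-epoxide should be recovered in high enantiomeric purity, the catalyst fixing its configuration; hindered terminal epoxides such as tert-butyloxirane are known substrates.

Step 7
Reactants: 10 (S)-propylene oxide; 11 but-3-enylmagnesium bromide
Product: 12 (S)-hept-6-en-2-ol
Conditions: CuI (10 mol %), THF, −30 → 0 °C; aqueous work-up
Reagents that add atoms: none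
Why: Copper-catalysed Grignard opening of the epoxide takes place by SN2 attack at the CH2 carbon, so the (S) carbinol centre of the chiral-pool epoxide is carried over unchanged as C10'.

Step 8
Reactants: 12 (S)-hept-6-en-2-ol
Product: 13 (S)-tert-butyl(hept-6-en-2-yloxy)dimethylsilane
Conditions: TBSCl, imidazole, DMF, 25 °C
Reagents that add atoms: tert-butyldimethylsilyl chloride (TBSCl), CC(C)(C)[Si](C)(C)Cl
Why: Silyl ether formation on an unhindered secondary alcohol is routine and keeps the C10' hydroxyl from acting as an alkoxide in step 11.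

Step 9
Reactants: 14 dimethyl (4R,5R)-2,2-dimethyl-1,3-dioxolane-4,5-dicarboxylate (acetonide of dimethyl L-tartrate)
Product: 16 (4S,5S)-2,2-dimethyl-4,5-divinyl-1,3-dioxolane, via dialdehyde 15 (not isolated)
Conditions: i-Bu2AlH (2.1 equiv), toluene, −78 °C; then Ph3P=CH2 (from Ph3PCH3Br and KN(SiMe3)2, THF), −78 → 40 °C
Reagents that add atoms: methyltriphenylphosphonium bromide, C[P+](c1ccccc1)(c1ccccc1)c1ccccc1.[Br-]
Why: Half-reduction of both esters to aluminium hemiacetals and Wittig methylenation of the aldehydes as they are released avoids handling the epimerisable, hydrate-forming dialdehyde; both stereocentres come from L-tartaric acid and only their descriptors change.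

Step 10
Reactants: 16 (4S,5S)-2,2-dimethyl-4,5-divinyl-1,3-dioxolane; 13 (S)-tert-butyl(hept-6-en-2-yloxy)dimethylsilane
Product: 17 tert-butyl{[(2S,6E)-7-[(4S,5S)-2,2-dimethyl-5-vinyl-1,3-dioxolan-4-yl]hept-6-en-2-yl]oxy}dimethylsilane
Conditions: 16 (3 equiv), second-generation Grubbs catalyst RuCl2(=CHPh)(PCy3)(H2IMes) (5 mol %), CH2Cl2, 40 °C
Reagents that add atoms: none
Why: Olefin cross-metathesis of the unhindered terminal alkene with one vinyl group of the C2-symmetric diene (used in excess; either vinyl group gives the same product, and the trans-divinyl dioxolane cannot ring-close) should equilibrate toward the E alkene favoured by the allylic branching.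

Step 11
Reactants: 5 2-[2-iodo-6-(methoxymethoxy)phenyl]-1,3-dioxolane; 9 (S)-2-[2-(methoxymethoxy)propan-2-yl]oxirane; 17 tert-butyl{[(2S,6E)-7-[(4S,5S)-2,2-dimethyl-5-vinyl-1,3-dioxolan-4-yl]hept-6-en-2-yl]oxy}dimethylsilane
Product: 18 (2S)-1-{2-[(E)-2-{(4S,5S)-5-[(1E,6S)-6-(tert-butyldimethylsilyloxy)hept-1-en-1-yl]-2,2-dimethyl-1,3-dioxolan-4-yl}vinyl]-3-(1,3-dioxolan-2-yl)-4-(methoxymethoxy)phenyl}-3-(methoxymethoxy)-3-methylbutan-2-ol
Conditions: Pd(OAc)2 (10 mol %), P(2-furyl)3 (22 mol %), norbornene (2 equiv), Cs2CO3 (2.5 equiv), 9 (2.5 equiv), 17 (1.5 equiv), MeCN, 70 °C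
Reagents that add atoms: none
Why: Proposed new method: zerovalent palladium inserts into the C6–I bond of 5, norbornene inserts, and palladation of C5–H gives the five-membered aryl–norbornyl palladacycle of divalent palladium; this is oxidised to tetravalent palladium by the CH2 terminus of epoxide 9 (directly or through its iodohydrin alkoxide), reductive elimination forms C5–CH2, and norbornene is extruded because both positions flanking the aryl–palladium bond are then substituted. The arylpalladium species inserts the vinyl group of 17 with the aryl group going to the terminal carbon, and syn β-hydride elimination of a C1' hydrogen gives the styrene; the closest known reaction type is the Catellani ortho alkylation of ortho-substituted aryl iodides with terminal epoxides terminated by a Heck reaction with acrylates, whereas termination by an unactivated allylic-acetal alkene is not established. No ring is closed and no stereocentre is created: the carbinol carbon is the untouched stereocentre of 9, and C1'=C2' is E because the elimination places the aryl group and C3' anti and leads to the conjugated alkene instead of the enol ether toward C3'. The order alkylation before vinylation is secured by the dioxolane on C1, which makes norbornene insertion faster than insertion of the hindered alkene and allows norbornene to leave only after C5 carries its substituent. The competing aryl–oxygen reductive elimination of the liberated cesium alkoxide (which would close a dihydrobenzofuran) is held back by the small, weakly donating phosphine, the moderate temperature and the excess of 17.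

Step 12
Reactants: 18 (2S)-1-{2-[(E)-2-{(4S,5S)-5-[(1E,6S)-6-(tert-butyldimethylsilyloxy)hept-1-en-1-yl]-2,2-dimethyl-1,3-dioxolan-4-yl}vinyl]-3-(1,3-dioxolan-2-yl)-4-(methoxymethoxy)phenyl}-3-(methoxymethoxy)-3-methylbutan-2-ol
Product: 19 3-[(2S)-2,3-dihydroxy-3-methylbutyl]-6-hydroxy-2-[(1E,3S,4S,5E,10S)-3,4,10-trihydroxyundeca-1,5-dien-1-yl]benzaldehyde (CNP0348098.1)
Conditions: 3 M aq. HCl/THF (1:2), 25 → 40 °C
Reagents that add atoms: water, O
Why: Acid-catalysed acetal hydrolysis should cleave the aryl dioxolane, both methoxymethyl ethers, the acetonide and the silyl ether in one operation, while the vicinal diol and the formyl-deactivated styrene disfavour ionisation at C3' and C4' and no stereocentre is touched.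

**Compound list**

1 | 3-iodophenol | Oc1cccc(I)c1 | starting material
2 | 1-iodo-3-(methoxymethoxy)benzene | COCOc1cccc(I)c1 | intermediate
3 | [2-iodo-6-(methoxymethoxy)phenyl]lithium | [Li]c1c(I)cccc1OCOC | intermediate
4 | 2-iodo-6-(methoxymethoxy)benzaldehyde | COCOc1cccc(I)c1C=O | intermediate
5 | 2-[2-iodo-6-(methoxymethoxy)phenyl]-1,3-dioxolane | COCOc1cccc(I)c1C1OCCO1 | intermediate
6 | 2-methylbut-3-en-2-ol | CC(C)(O)C=C | starting material
7 | 3-(methoxymethoxy)-3-methylbut-1-ene | COCOC(C)(C)C=C | intermediate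
8 | rac-2-[2-(methoxymethoxy)propan-2-yl]oxirane | COCOC(C)(C)C1CO1 | intermediate
9 | (S)-2-[2-(methoxymethoxy)propan-2-yl]oxirane | COCOC(C)(C)[C@@H]1CO1 | intermediate
10 | (S)-propylene oxide | C[C@H]1CO1 | starting material
11 | but-3-enylmagnesium bromide | C=CCC[Mg]Br | starting material
12 | (S)-hept-6-en-2-ol | C[C@H](O)CCCC=C | intermediate
13 | (S)-tert-butyl(hept-6-en-2-yloxy)dimethylsilane | C[C@H](O[Si](C)(C)C(C)(C)C)CCCC=C | intermediate
14 | dimethyl (4R,5R)-2,2-dimethyl-1,3-dioxolane-4,5-dicarboxylate | COC(=O)[C@@H]1OC(C)(C)O[C@H]1C(=O)OC | starting material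
15 | (4R,5R)-2,2-dimethyl-1,3-dioxolane-4,5-dicarbaldehyde (formed as its aluminium hemiacetal) | O=C[C@@H]1OC(C)(C)O[C@H]1C=O | intermediate
16 | (4S,5S)-2,2-dimethyl-4,5-divinyl-1,3-dioxolane | C=C[C@@H]1OC(C)(C)O[C@H]1C=C | intermediate
17 | tert-butyl{[(2S,6E)-7-[(4S,5S)-2,2-dimethyl-5-vinyl-1,3-dioxolan-4-yl]hept-6-en-2-yl]oxy}dimethylsilane | C[C@H](O[Si](C)(C)C(C)(C)C)CCC/C=C/[C@@H]1OC(C)(C)O[C@H]1C=C | intermediate
18 | (2S)-1-{2-[(E)-2-{(4S,5S)-5-[(1E,6S)-6-(tert-butyldimethylsilyloxy)hept-1-en-1-yl]-2,2-dimethyl-1,3-dioxolan-4-yl}vinyl]-3-(1,3-dioxolan-2-yl)-4-(methoxymethoxy)phenyl}-3-(methoxymethoxy)-3-methylbutan-2-ol | C[C@H](O[Si](C)(C)C(C)(C)C)CCC/C=C/[C@@H]1OC(C)(C)O[C@H]1/C=C/c2c(C[C@H](O)C(C)(C)OCOC)ccc(OCOC)c2C3OCCO3 | intermediate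
19 | 3-[(2S)-2,3-dihydroxy-3-methylbutyl]-6-hydroxy-2-[(1E,3S,4S,5E,10S)-3,4,10-trihydroxyundeca-1,5-dien-1-yl]benzaldehyde | C[C@H](O)CCC/C=C/[C@H](O)[C@@H](O)/C=C/c1c(C[C@H](O)C(C)(C)O)ccc(O)c1C=O | target

**Step count and risks**

Total step count: 12. Longest linear sequence: 5 steps (for example steps 1, 2, 3, 11, 12).

Steps most likely to fail:

1. Step 11 (the proposed three-component coupling). The arylpalladium intermediate may form the aryl–oxygen bond with the neighbouring alkoxide faster than it inserts the hindered alkene. Alternatively 5 may undergo a direct Heck reaction before norbornene inserts, or β-hydride elimination may run toward C3'. Fallback with known reactions, making the two bonds one after the other: the route sets out from acetal 5. Electrophilic bromination para to the methoxymethoxy group (NBS, MeCN) gives 2-[3-bromo-2-iodo-6-(methoxymethoxy)phenyl]-1,3-dioxolane F1. A Mizoroki–Heck reaction of F1 with alkene 17 under phosphine-free conditions (Pd(OAc)2, Bu4NCl, NaHCO3, DMF, 60 °C) reacts at the carbon–iodine bond only and gives the (E)-styrenyl aryl bromide F2. Bromine–lithium exchange on F2 (t-BuLi, THF, −78 °C) and opening of epoxide 9 at its CH2 terminus in the presence of BF3·OEt2 forms C5–CH2 and returns to compound 18.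

2. Step 12 (global deprotection). Ionisation at the allylic carbinols C3' and C4' (solvolysis, allylic transposition, cyclisation) may set in while the slow cleavage of the tertiary methoxymethyl ether is still incomplete. Fallback that moves the hard cleavages to aprotic, buffered conditions: from 18, Me3SiOTf and 2,2'-bipyridyl in CH2Cl2 at 0 °C followed by water remove both methoxymethyl ethers and the aryl dioxolane. This gives 3-[(2S)-2,3-dihydroxy-3-methylbutyl]-2-[(E)-2-{(4S,5S)-5-[(1E,6S)-6-(tert-butyldimethylsilyloxy)hept-1-en-1-yl]-2,2-dimethyl-1,3-dioxolan-4-yl}vinyl]-6-hydroxybenzaldehyde F3. Acetonide and silyl ether of F3 are then hydrolysed with the weak acid AcOH/H2O/THF (3:1:1) at 45 °C, returning to target 19.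

3. Step 10 (cross-metathesis). A statistical second metathesis at the remaining vinyl group and incomplete E selectivity at C5'=C6' may give a mixture that is hard to separate. Fallback by Julia–Kocienski olefination:
 - Aldehyde part, from diester 14: LiAlH4 reduction gives [(4S,5S)-2,2-dimethyl-1,3-dioxolane-4,5-diyl]dimethanol F4. Monosilylation (NaH, TBSCl, THF) gives [(4S,5S)-5-{[tert-butyl(dimethyl)silyl]oxymethyl}-2,2-dimethyl-1,3-dioxolan-4-yl]methanol F5. Swern oxidation gives (4R,5S)-5-{[tert-butyl(dimethyl)silyl]oxymethyl}-2,2-dimethyl-1,3-dioxolane-4-carbaldehyde F6, and Wittig methylenation gives tert-butyl{[(4S,5S)-2,2-dimethyl-5-vinyl-1,3-dioxolan-4-yl]methoxy}dimethylsilane F7. Bu4NF frees [(4S,5S)-2,2-dimethyl-5-vinyl-1,3-dioxolan-4-yl]methanol F8, and a second Swern oxidation gives (4R,5S)-2,2-dimethyl-5-vinyl-1,3-dioxolane-4-carbaldehyde F9.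
 - Sulfone part, from alkene 13: ozonolysis with NaBH4 work-up gives (S)-5-(tert-butyldimethylsilyloxy)hexan-1-ol F10. Mitsunobu reaction with 1-phenyl-1H-tetrazole-5-thiol (PPh3, DIAD) gives 5-{[(5S)-5-(tert-butyldimethylsilyloxy)hexyl]sulfanyl}-1-phenyl-1H-tetrazole F11. Oxidation (H2O2, (NH4)6Mo7O24, EtOH) gives 5-{[(5S)-5-(tert-butyldimethylsilyloxy)hexyl]sulfonyl}-1-phenyl-1H-tetrazole F12.
 - Coupling: deprotonation of F12 with KN(SiMe3)2 in DME at −60 °C and addition of F9 gives the E alkene and returns to compound 17.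

**Further compounds**

F1 | step 11 | 2-[3-bromo-2-iodo-6-(methoxymethoxy)phenyl]-1,3-dioxolane | COCOc1ccc(Br)c(I)c1C1OCCO1
F2 | step 11 | 2-{3-bromo-2-[(E)-2-{(4S,5S)-5-[(1E,6S)-6-(tert-butyldimethylsilyloxy)hept-1-en-1-yl]-2,2-dimethyl-1,3-dioxolan-4-yl}vinyl]-6-(methoxymethoxy)phenyl}-1,3-dioxolane | C[C@H](O[Si](C)(C)C(C)(C)C)CCC/C=C/[C@@H]1OC(C)(C)O[C@H]1/C=C/c2c(Br)ccc(OCOC)c2C3OCCO3
F3 | step 12 | 3-[(2S)-2,3-dihydroxy-3-methylbutyl]-2-[(E)-2-{(4S,5S)-5-[(1E,6S)-6-(tert-butyldimethylsilyloxy)hept-1-en-1-yl]-2,2-dimethyl-1,3-dioxolan-4-yl}vinyl]-6-hydroxybenzaldehyde | C[C@H](O[Si](C)(C)C(C)(C)C)CCC/C=C/[C@@H]1OC(C)(C)O[C@H]1/C=C/c2c(C[C@H](O)C(C)(C)O)ccc(O)c2C=O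
F4 | step 10 | [(4S,5S)-2,2-dimethyl-1,3-dioxolane-4,5-diyl]dimethanol | OC[C@@H]1OC(C)(C)O[C@H]1CO
F5 | step 10 | [(4S,5S)-5-{[tert-butyl(dimethyl)silyl]oxymethyl}-2,2-dimethyl-1,3-dioxolan-4-yl]methanol | CC(C)(C)[Si](C)(C)OC[C@@H]1OC(C)(C)O[C@H]1CO
F6 | step 10 | (4R,5S)-5-{[tert-butyl(dimethyl)silyl]oxymethyl}-2,2-dimethyl-1,3-dioxolane-4-carbaldehyde | CC(C)(C)[Si](C)(C)OC[C@@H]1OC(C)(C)O[C@H]1C=O
F7 | step 10 | tert-butyl{[(4S,5S)-2,2-dimethyl-5-vinyl-1,3-dioxolan-4-yl]methoxy}dimethylsilane | CC(C)(C)[Si](C)(C)OC[C@@H]1OC(C)(C)O[C@H]1C=C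
F8 | step 10 | [(4S,5S)-2,2-dimethyl-5-vinyl-1,3-dioxolan-4-yl]methanol | OC[C@@H]1OC(C)(C)O[C@H]1C=C
F9 | step 10 | (4R,5S)-2,2-dimethyl-5-vinyl-1,3-dioxolane-4-carbaldehyde | O=C[C@@H]1OC(C)(C)O[C@H]1C=C
F10 | step 10 | (S)-5-(tert-butyldimethylsilyloxy)hexan-1-ol | C[C@H](O[Si](C)(C)C(C)(C)C)CCCCO
F11 | step 10 | 5-{[(5S)-5-(tert-butyldimethylsilyloxy)hexyl]sulfanyl}-1-phenyl-1H-tetrazole | C[C@H](O[Si](C)(C)C(C)(C)C)CCCCSc1nnnn1-c1ccccc1
F12 | step 10 | 5-{[(5S)-5-(tert-butyldimethylsilyloxy)hexyl]sulfonyl}-1-phenyl-1H-tetrazole | C[C@H](O[Si](C)(C)C(C)(C)C)CCCCS(=O)(=O)c1nnnn1-c1ccccc1
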